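The rate constants were chosen freely; the run is a simulation.

Pure target cannot be had from this scheme: as it forms, it turns into isomer of the product and back.

    starting material → intermediate A (k1 = 2.60 × 10⁻⁵ s⁻¹)
    intermediate A → intermediate B (k2 = 2.67 × 10⁻⁵ s⁻¹)
    intermediate B → intermediate C (k3 = 1.17 × 10⁻⁵ s⁻¹)
    intermediate C → target (k4 = 1.21 × 10⁻⁵ s⁻¹)
    intermediate B → decomposed reagent (k5 = 3.88 × 10⁻⁶ s⁻¹)
    target ⇌ isomer of the product (K6 = 0.52, k6 = 9.83 × 10⁻⁶ s⁻¹)

| setting | Thursday's | Tuesday's | Monday's |
|---|---|---|---|
| starting material | 0.050 M | 0.050 M | 0.050 M |
| remark | a single well-mixed tank run continuously and read at steady state, 500 h in it on average | everything together in a closed stirred flask, run for 50 h | one stirred flow tank at steady state, fed with the mixture as stated, mean residence time 50 h |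
| time |  | 50 h |  |

- the set-up with the highest share of target in all that became target or isomer of the product, at the outlet or at the end ("none" if the first two lie within 2 percentage points) (Thursday's / Tuesday's / Monday's / none)
- share of target in all that became target or isomer of the product, at the outlet or at the end, Thursday's
- share of target in all that became target or isomer of the product, at the outlet or at the end, Tuesday's
- share of target in all that became target or isomer of the product, at the outlet or at the end, Monday's

I reckoned the rate of loss of the target's lead and worked with the fraction left. Let the share be [target]/([target]+[isomer of the product]). Fresh target is pure, but the share sinks towards a floor, the equilibrium share, 65.8%. This is thermodynamic control; anything above the floor is kinetic, and I called it the excess.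

The way back has the constant 1.89 × 10⁻⁵ s⁻¹. The excess therefore shrinks at the sum of both directions, 2.87 × 10⁻⁵ s⁻¹, which is 2.92 times the forward constant. In a tank, the outflow competes with that shrinking. So the excess left, the fraction of the fresh excess that reaches the outlet, is one over one plus that sum times the residence time.

Thursday's tank keeps 1.90% of the excess, which gave me a share of 66.4%. Monday's tank, at 50 h on average, keeps 16.2%, which gave me 71.3%. In Tuesday's flask the relaxation half-life of 6.70 h is shorter than the run of 50 h, but target keeps arriving through a chain. I stopped there and committed to no number for Tuesday's.

The forecast chose Tuesday's, with 66.4% for Thursday's, 76.2% for Tuesday's and 71.3% for Monday's. Its ground was that “younger product is richer in target”. On the tanks, it and I stood at the same figures.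

The simulation gave 66.4% for Thursday's, 76.2% for Tuesday's and 71.3% for Monday's, so Tuesday's came highest. The forecast held.

The reverse step, isomer of the product to target, is the main reason for Thursday's share. With that reverse step, Thursday's tank keeps 1.90% of the excess above a floor of 65.8%. Without it, Thursday's tank has no such floor and the constant falls to 9.83 × 10⁻⁶ s⁻¹, so the fraction left of pure target is 5.35%. Thursday's tank with that step taken out read 5.35%.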